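(The rate constants were chosen freely; the rest is arithmetic.)

Follow one Z through this flask and time each wait on its road to J.

    Z → X (k1 = 0.0384 /h)
    Z ⇌ Q (K2 = 38, k2 = 0.0109 /h)
    X ⇌ L (K3 = 0.91, k3 = 0.0782 /h)
    Q → E (k4 = 0.0441 /h)
    E ⇌ G (K5 = 6.14, k5 = 0.0457 /h)
    L → J (k6 = 0.187 /h)
    Z + J ⇌ Z.J, settled at all times (K7 = 66.7 /M)

the same everywhere: Z 0.010 M

| charge | time | remark |
|---|---|---|
| north-east | 25 h | everything together in a closed stirred flask, run for 25 h |
| south | 25 h | a tube with plug flow, the mixed feed as stated, residence time 25 h |
| east |  | a single well-mixed tank run continuously and read at steady state, 25 h in it on average |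

- a species is counted by the Z in it: one Z.J counts as two
- amounts and yields of J count Z.J too
- the stated concentrations are those of everything mixed, before any reaction; amounts are the same in each set-up
- in an amount of J, one Z.J counts as one J
- run time (north-east): 25 h

- the set-up with the highest amount of J at the outlet or at the end, in percent of the Z put in ("none" if the first two lie within 2 percentage points) (north-east / south / east / none)
- amount of J at the outlet or at the end, in percent of the Z put in, north-east
- amount of J at the outlet or at the end, in percent of the Z put in, south
- amount of J at the outlet or at the end, in percent of the Z put in, east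

I reckon the road as two stages. [Z] falls with constant a = 0.0493 /h, the sum of its two ways out, and a share s = 77.9 % of it goes to X, because the way back from Q, 2.87 × 10⁻⁴ /h, is slower than the way on from Q, 0.0441 /h. I leave Z.J out of my reckoning.

X and L form one pool that empties with two constants. The slower is the pool's drain constant, b = 0.0483 /h. The faster, f = 0.303 /h, costs a delay d, its inverse, of 3.30 h.

Here is the crossing: a and b nearly tie, so neither stage is the rate-limiting step, and J grows as behind two equal stages of mean constant m = 0.0488 /h:

y = s·[1 − (1 + u)·exp(−u)], with u = m·(t − d)

North-east, and south, whose every parcel lives the same 25 h: u = 1.06, y = 22.3 %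

The neighbour, the north-east flask left until 40 h: u = 1.79, y = 41.6 %

The two flasks differ in nothing but the time, yet in my curve 1.60 times the time gives the neighbour twice the J.

In the east tank each stage passes its constant over that constant plus w = 0.0400 /h, and the first stage passes 0.0384 /h over a + w:

y = 20.8 %

The forecast says none, with 22.2 %, 22.2 % and 19.9 %, and sets the tank's loss down to “back-mixing through the slow Z → X ⇌ L → J chain”.

The run gives 22.1 % north-east, 22.1 % south and 19.9 % east, so the answer is none, and my east figure stands 0.90 percentage points above the run. With a = 0.0493 /h against b = 0.0483 /h, my curve gives the north-east flask 22.3 %, where the run holds J, Z.J counted, at 22.1 %, less than Z at 27.2 %. For the flask left until 40 h the curve gives 41.6 %, where the run holds J, Z.J counted, at 40.7 %, more than Z at 13.2 %, and in the north-east flask Z and J stand equal at 26.9 h.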